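Decide first how much capture agent to charge: these flasks run from 0.0500 to 0.375 of the substrate charge, and you want to know what that does to open intermediate at the end.

all flasks: substrate 0.80 M; free catalyst 16 mM

| run | coupling partner | capture agent | remark | time |
|---|---|---|---|---|
| winter | 0.96 M | 0.052 M | run made earlier |  |
| dusk | 0.96 M | 0.34 M | run made earlier |  |
| Sunday's | 0.960 M | 0.0400 M |  | 25 h |
| Thursday's | 0.960 M | 0.0800 M |  | 25 h |
| Wednesday's | 0.960 M | 0.150 M |  | 25 h |
| Friday's | 0.960 M | 0.300 M |  | 25 h |

- winter (time / h: open intermediate / %, product / %): 1.33: 7.1, 4.1; 3.00: 8.6, 12.6; 6.00: 9.3, 24.6; 10.0: 8.3, 35.6; 12.0: 8.1, 39.7; 20.0: 7.4, 50.0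
- dusk (time / h: open intermediate / %, product / %): 1.33: 6.7, 3.5; 2.50: 7.4, 10.0; 4.00: 7.2, 14.3; 6.00: 7.7, 21.5; 10.0: 6.0, 30.3; 20.0: 4.3, 40.3

(standard deviation of a reading: 0.3 percentage points)

- amount of open intermediate at the end, in percent of the substrate charged for Sunday's, Thursday's, Wednesday's, Friday's, in this order
- the course of these numbers from the first flask to the last (rises all the way / falls, then rises / rises, then falls / falls all the way / hardly changes)

- "hardly changes" means that all values lie within two and a half points (for a concentration: within two and a half percent of the largest)

Start from the winter run, where product gains 10 percentage points between 12.0 h and 20.0 h. So the open intermediate standing there, 7.4%, turns over in about 5.75 h, which is shorter than the 25 h of the new flasks. You may therefore treat it as a quasi-steady state, with its level equal to supply over drain.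

Now assume that supply and the coupling drain match between winter and dusk, and that the capture drain grows in proportion to x, the capture agent as a fraction of the substrate charge. The level is then its capture-free value L divided by one plus x/h. The late readings, 7.4% in winter and 4.3% at dusk, give h = 0.434, the half-way charge, a selectivity factor: the fraction x at which capture drains open intermediate as fast as coupling does at that late stage of a run. It is a reading, and it carries the scatter of 0.3 points on a gap of 3.1 points.

So the row should fall with each flask, and L cancels in the ratio: Friday's level should be 0.598 of Sunday's.

The forecast gives 7.1%, 6.6%, 5.7%, 4%, falls all the way: “the agent slowly drains the intermediate into a dead end”; its Friday-to-Sunday ratio of 0.563 lies below this reckoning's.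

The flasks give 7.32%, 6.65%, 5.66%, 4.15%: falls all the way.

    open intermediate + capture agent → trapped intermediate (k = 0.460 /M/h)
    substrate + free catalyst → spent catalyst (k = 0.150 /M/h)
    coupling partner + free catalyst + open intermediate → free catalyst + product (k = 54.0 /M²/h)
    substrate + free catalyst → free catalyst + open intermediate (k = 6.00 /M/h)

Friday's level stands at 0.567 of Sunday's, beside the reckoned 0.598. Part of the fall from Sunday's flask to Friday's comes from the capture step: with the passage of open intermediate and capture agent into trapped intermediate taken away, the change between these two flasks is 0 points instead of −3.2 points, and open intermediate in Friday's flask stands at 8.08% instead of 4.15%. Carried to that capture-free flask, the half-way charge multiplies Friday's 4.15% by 1.86 and gives 7.73%, beside the 8.08% it holds.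

All runs stem from a simulated flask for an exercise; the scatter is artificial.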